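**Plan**

- Hardest point: the only stereocentre, Cα, is an enolisable α-ketol carbon between the C6 aryl ketone and the benzylic CβH2. The C3=C4 olefin of the pyran ring rules out the hydrogenolytic and olefin-oxidising tactics normally used to make such ketols.
- Cuts: first Cα–Cβ (key step), then C6–C(=O). Ring A and the pyran ring are bought together as precocene I, and ring B is bought as a 4-oxybenzyl alcohol.
- Enabling feature: ring B carries its OH para to Cβ, so Cβ can be delivered as the exocyclic CH2 of a p-quinone methide. Ring A carries the O7 methyl ether ortho to the C6 ketone, and O7, C=O and the α-OH together form the O,O,O-chelate of a chiral dinuclear zinc enolate.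
- Forward: C6 of precocene I is glycoloylated (steps 1–2). A base-triggered latent quinone methide is made from ring B (steps 3–4). The two unprotected halves are joined in step 5.
- Stereochemistry: Cα-(S) is set in the C–C bond-forming step by the (R,R)-linked-BINOL/zinc catalyst, and no later step touches it.

Key step: step 5

Assumption: the facial preference of the zinc/linked-BINOL enolate known for β-unsubstituted vinyl ketones ((S,S)-ligand gives the 2R ketol) is taken to hold for the quinone methide, hence the (R,R)-ligand for Cα-(S); should the sense be reversed, the antipodal ligand is used.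

Step 1
Reactants: 1 precocene I (7-methoxy-2,2-dimethyl-2H-chromene); 2 acetoxyacetyl chloride
Product: 3 2-(7-methoxy-2,2-dimethyl-2H-chromen-6-yl)-2-oxoethyl acetate
Conditions: SnCl4 (1.1 equiv), CH2Cl2, −78 to −30 °C; aqueous work-up
Reagents that add atoms: none
Why: Friedel–Crafts acylation should go to C6, which is para to O1 and ortho to O7 and is the most nucleophilic open position (C8 lies between two oxygens, C3 is shielded by the gem-dimethyl group), while the low temperature limits acid attack on the C3=C4 olefin.

Step 2
Reactants: 3 2-(7-methoxy-2,2-dimethyl-2H-chromen-6-yl)-2-oxoethyl acetate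
Product: 4 2-hydroxy-1-(7-methoxy-2,2-dimethyl-2H-chromen-6-yl)ethan-1-one
Conditions: K2CO3 (10 mol %), MeOH, 0 °C
Reagents that add atoms: none
Why: Base-catalysed transesterification (Zemplén-type methanolysis) should remove the primary acetate without touching the aryl ketone, the methyl ether or the olefin, and no stereocentre is involved.

Step 3
Reactants: 5 4-(hydroxymethyl)phenyl acetate
Product: 6 4-{[(tert-butoxycarbonyl)oxy]methyl}phenyl acetate
Conditions: Boc2O (1.1 equiv), DMAP (5 mol %), CH2Cl2, 0 °C to rt
Reagents that add atoms: di-tert-butyl dicarbonate, CC(C)(C)OC(=O)OC(=O)OC(C)(C)C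
Why: DMAP-catalysed O-tert-butoxycarbonylation of a primary benzylic alcohol is standard, and the aryl acetate keeps the ring too electron-poor for the new benzylic carbonate to ionise.

Step 4
Reactants: 6 4-{[(tert-butoxycarbonyl)oxy]methyl}phenyl acetate
Product: 7 tert-butyl 4-hydroxybenzyl carbonate
Conditions: immobilised Candida antarctica lipase B, n-BuOH (3 equiv), MTBE, 30 °C
Reagents that add atoms: none
Why: Lipase-catalysed alcoholysis of a phenolic acetate runs without base, so the phenol should be freed without passing through the phenoxide that would trigger 1,6-elimination, and the bulky tert-butyl carbonate is a poor enzyme substrate.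

Step 5
Reactants: 4 2-hydroxy-1-(7-methoxy-2,2-dimethyl-2H-chromen-6-yl)ethan-1-one; 7 tert-butyl 4-hydroxybenzyl carbonate
Product: 9 lespeflorin C7 [(S)-2-hydroxy-3-(4-hydroxyphenyl)-1-(7-methoxy-2,2-dimethyl-2H-chromen-6-yl)propan-1-one], via p-quinone methide 8 (not isolated)
Conditions: Et2Zn (20 mol %), (R,R)-linked-BINOL [3,3''-(oxydimethylene)-bridged bis-BINOL] (5 mol %), MS 3 Å, THF, 0 °C; 4 (2 equiv), 7 added over 12 h
Reagents that add atoms: none
Why: Proposed new method: the basic zinc aryloxide/alkoxide sites of the catalyst deprotonate the phenol of 7, whose phenoxide expels tert-butyl carbonate by 1,6-elimination (the fragmentation of self-immolative p-hydroxybenzyl linkers) to give 8, CO2 and a zinc tert-butoxide that turns 4 into its chelated (Z)-zinc enolate; attack of the enolate carbon on the exocyclic CH2 of 8 (1,6-conjugate addition, driven by rearomatisation of ring B) forms Cα–Cβ, and the zinc phenoxide of 9 hands the metal to the next molecule of 7, so that 8 is released only as fast as the catalyst turns over. The closest known reaction types are the direct zinc/linked-BINOL Michael addition of unprotected 2-hydroxy-2'-methoxyacetophenone to β-unsubstituted vinyl ketones and the zinc-enolate allylation of unprotected α-hydroxy ketones with allyl carbonates, where the carbonate leaving group is likewise the only base; what is new is the unsubstituted quinone methide, released in situ, as the acceptor. No ring is closed. The only new stereocentre, Cα, is controlled by the ligand: O7 (methoxy), the ketone oxygen and the α-oxygen hold the enolate flat on the dinuclear zinc core and the binaphthyl wall leaves one face open, the (R,R)-ligand being chosen for Cα-(S). The step needs C- over O-alkylation and enolate over phenoxide attack: O-adducts are p-hydroxybenzyl ethers that revert to 8 by the same 1,6-elimination whereas the C-adduct cannot, and excess 4 together with slow addition of 7 keeps the enolate the dominant nucleophile. A second alkylation and racemisation should be held back because the tertiary Cα–H of 9 is deprotonated far more slowly than the CH2 of 4, and the C3=C4 olefin is inert to every species present.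

**Compound list**

1 | precocene I (7-methoxy-2,2-dimethyl-2H-chromene) | COc1cc2c(cc1)C=CC(C)(C)O2 | starting material
2 | acetoxyacetyl chloride | CC(=O)OCC(=O)Cl | starting material
3 | 2-(7-methoxy-2,2-dimethyl-2H-chromen-6-yl)-2-oxoethyl acetate | COc1cc2c(cc1C(=O)COC(C)=O)C=CC(C)(C)O2 | intermediate
4 | 2-hydroxy-1-(7-methoxy-2,2-dimethyl-2H-chromen-6-yl)ethan-1-one | COc1cc2c(cc1C(=O)CO)C=CC(C)(C)O2 | intermediate
5 | 4-(hydroxymethyl)phenyl acetate | CC(=O)Oc1ccc(CO)cc1 | starting material
6 | 4-{[(tert-butoxycarbonyl)oxy]methyl}phenyl acetate | CC(=O)Oc1ccc(COC(=O)OC(C)(C)C)cc1 | intermediate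
7 | tert-butyl 4-hydroxybenzyl carbonate | CC(C)(C)OC(=O)OCc1ccc(O)cc1 | intermediate
8 | p-quinone methide (4-methylidenecyclohexa-2,5-dien-1-one), not isolated | C=C1C=CC(=O)C=C1 | intermediate
9 | lespeflorin C7, (S)-2-hydroxy-3-(4-hydroxyphenyl)-1-(7-methoxy-2,2-dimethyl-2H-chromen-6-yl)propan-1-one | COc1cc2c(cc1C(=O)[C@@H](O)Cc1ccc(O)cc1)C=CC(C)(C)O2 | target

Total step count: 5
Longest linear sequence: 3 steps (1 → 3 → 4 → 9)

**Steps most likely to fail**

Step 5 (Proposed new method).
- What may go wrong: oligomerisation of the quinone methide by C-alkylation of phenoxides may outrun capture by the enolate. Facial selectivity may be poor with so small and reactive an acceptor. Binding of CO2 or phenol may erode the basicity of the catalyst.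
- The fallback sets out from 4 and comes back at 9. It uses known chemistry and moves the stereochemical event from C–C bond formation to a reduction.
- Compound 4 is condensed with 4-hydroxybenzaldehyde (piperidinium acetate, toluene, water separator; aldol condensation, the α-hydroxy enone tautomerising) to 3-(4-hydroxyphenyl)-1-(7-methoxy-2,2-dimethyl-2H-chromen-6-yl)propane-1,2-dione F1.
- The C2 carbonyl of F1 is then reduced by asymmetric transfer hydrogenation (RuCl[(S,S)-TsDPEN](p-cymene), HCO2H/Et3N, 10 °C).
- This reaction type is known to stop at the 2-hydroxy ketone with 1-aryl-1,2-diketones. It should spare the donor-deactivated, ortho-substituted C1 ketone and the C3=C4 olefin. The (S,S)-catalyst is expected to give the (S)-ketol 9.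

Step 1.
- What may go wrong: hydrochlorination or oligomerisation at C3=C4 by the acid set free, competing acylation at C3, or Lewis-acid demethylation at O7 after chelation to the new ketone.
- The fallback sets out from 1 and comes back at 4. It replaces electrophilic acylation by formylation plus umpolung C1 homologation.
- Vilsmeier–Haack formylation (POCl3, DMF, 0 °C to rt, then aqueous NaOAc) should give 7-methoxy-2,2-dimethyl-2H-chromene-6-carbaldehyde F2.
- Thiazolium-carbene-catalysed hydroxymethylation of F2 with paraformaldehyde (iPr2NEt, THF, 60 °C; crossed acyloin reaction with formaldehyde) should then give 4.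

Step 4.
- What may go wrong: premature 1,6-elimination of the carbonate once the phenol is free, with self-condensation on concentration or storage, or slow enzymatic attack on the carbonate.
- The fallback gives up the Cα–Cβ cut and takes the stereocentre from the chiral pool. It sets out from 1 and comes back at 9.
- Commercial (S)-3-(4-hydroxyphenyl)lactic acid, which has the same spatial arrangement at Cα as 9, is peracetylated (Ac2O, pyridine) to (S)-2-acetoxy-3-(4-acetoxyphenyl)propanoic acid F3.
- F3 is converted with oxalyl chloride and catalytic DMF into (S)-2-acetoxy-3-(4-acetoxyphenyl)propanoyl chloride F4.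
- F4 acylates 1 at C6 (SnCl4, CH2Cl2, −78 °C; Friedel–Crafts acylation with α-acyloxy acid chlorides is known to keep configuration) to give the O,O'-diacetate of lespeflorin C7 F5.
- Both acetates of F5 are removed with catalytic K2CO3 in MeOH at −10 °C to give 9.

**Further compounds**

F1 | step 5 | 3-(4-hydroxyphenyl)-1-(7-methoxy-2,2-dimethyl-2H-chromen-6-yl)propane-1,2-dione | COc1cc2c(cc1C(=O)C(=O)Cc1ccc(O)cc1)C=CC(C)(C)O2
F2 | step 1 | 7-methoxy-2,2-dimethyl-2H-chromene-6-carbaldehyde | COc1cc2c(cc1C=O)C=CC(C)(C)O2
F3 | step 4 | (S)-2-acetoxy-3-(4-acetoxyphenyl)propanoic acid | OC(=O)[C@@H](OC(C)=O)Cc1ccc(OC(C)=O)cc1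
F4 | step 4 | (S)-2-acetoxy-3-(4-acetoxyphenyl)propanoyl chloride | ClC(=O)[C@@H](OC(C)=O)Cc1ccc(OC(C)=O)cc1
F5 | step 4 | O,O'-diacetate of lespeflorin C7 | COc1cc2c(cc1C(=O)[C@@H](OC(C)=O)Cc1ccc(OC(C)=O)cc1)C=CC(C)(C)O2
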